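**Strategy.** Ring A is disconnected at C1–C2 and C4–C5. What remains is ring B (C5–C10) carrying the complete C9 side chain, plus a three-carbon unit C2–C3–C4 that is brought in as a pent-4-enoate ester on an oxygen at C7. The key step exploits the allylic array C5=C6–C7–O of ring B and a vinyl group (C1) on quaternary C10: in one pot, an Ireland–Claisen rearrangement moves the ester α-carbon (C4) from the C7 oxygen to the β face of C5, and ring-closing metathesis then joins C1 to C2, closing ring A trans-fused. The precursor is a cyclohex-2-enyl pent-4-enoate assembled by an asymmetric Diels–Alder reaction of an oxidised geraniol ether.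

Key step: step 10

Remark: the labdane numbers of the target (C1–C20) are used for every intermediate; β is the face of ring B that carries the C20 methyl group, α the opposite face.
Assumption: the catalyst of step 4 is written with the (S)-configured oxazaborolidine on the basis of the accepted pre-transition-state model for α-substituted enals; its mirror image would be used if the model pointed to the other face of this enal.

**Step 1**
Reactants: 1 geraniol
Product: 2 geranyl tert-butyldimethylsilyl ether
Conditions: TBSCl, imidazole, DMF, 0 °C → rt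
Reagents that add atoms: tert-butyldimethylsilyl chloride, CC(C)(C)[Si](C)(C)Cl
Why: Silyl ether protection of the primary allylic alcohol masks C15–OH in a form that should survive the later amide bases, hydride and Lewis acids; no stereocentre is formed.

**Step 2**
Reactants: 2 geranyl tert-butyldimethylsilyl ether
Product: 4 (2E,6E)-8-(tert-butyldimethylsilyloxy)-2,6-dimethylocta-2,6-dienal, via allylic alcohol 3 (not isolated)
Conditions: SeO2 (0.3 equiv), t-BuOOH, salicylic acid (cat.), CH2Cl2, rt; then MnO2, CH2Cl2, rt
Reagents that add atoms: tert-butyl hydroperoxide, CC(C)(C)OO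
Why: Selenium dioxide allylic oxidation (ene reaction, then [2,3]-sigmatropic shift) should attack the more electron-rich terminal olefin at its E methyl group, and MnO2 takes the allylic alcohol to the E enal, whose geometry later fixes the C9/C10 relationship.

**Step 3**
Reactants: 5 but-3-en-2-one
Product: 6 2-(triisopropylsilyloxy)buta-1,3-diene
Conditions: iPr3SiOTf, Et3N, Et2O, 0 °C
Reagents that add atoms: triisopropylsilyl triflate, CC(C)[Si](C(C)C)(C(C)C)OS(=O)(=O)C(F)(F)F
Why: Soft enolisation and O-silylation of the methyl ketone gives the acid-tolerant 2-siloxy diene; no stereocentre is formed.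

**Step 4**
Reactants: 4 (2E,6E)-8-(tert-butyldimethylsilyloxy)-2,6-dimethylocta-2,6-dienal, 6 2-(triisopropylsilyloxy)buta-1,3-diene
Product: 7 (1S,6S)-6-[(3E)-5-(tert-butyldimethylsilyloxy)-3-methylpent-3-en-1-yl]-1-methyl-4-(triisopropylsilyloxy)cyclohex-3-ene-1-carbaldehyde (ring B: C10 with CH3 β and CHO α, C9 side chain β, C7 silyl enol ether)
Conditions: 6 (2 equiv), oxazaborolidinium triflimide (20 mol%) from (S)-3,3-diphenyl-1-(o-tolyl)tetrahydro-1H,3H-pyrrolo[1,2-c][1,3,2]oxazaborole and HN(SO2CF3)2, CH2Cl2, −78 → −40 °C
Reagents that add atoms: none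
Why: Lewis-acid-catalysed enantioselective Diels–Alder reaction: the 2-siloxy diene adds with para regiochemistry (its CH2 next to the siloxy carbon bonds to the enal β-carbon), the suprafacial addition to the E enal places the C10 methyl and the C9 side chain cis, and the chiral oxazaborolidinium ion shields one face of the coordinated enal, which sets the absolute configuration of C9 and C10 together.

**Step 5**
Reactants: 7 ring-B aldehyde
Product: 8 10α-vinyl analogue of 7 (CHO replaced by CH=CH2; C9 and C10 unchanged)
Conditions: Ph3PCH3Br, KN(SiMe3)2, THF, 0 °C; then 7, −78 → 0 °C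
Reagents that add atoms: methyltriphenylphosphonium bromide, C[P+](c1ccccc1)(c1ccccc1)c1ccccc1.[Br-]
Why: Wittig methylenation of the non-enolisable α-quaternary aldehyde turns C1 into the vinyl group needed for the metathesis; the silyl enol ether and silyl ether are inert to the ylide and no stereocentre is touched.

**Step 6**
Reactants: 8 10α-vinyl silyl enol ether
Product: 9 ring-B enone (C7=O, C5=C6; C10 with CH3 β and vinyl α; C9 side chain β)
Conditions: Pd(OAc)2 (1.1 equiv), MeCN, 40 °C
Reagents that add atoms: none
Why: Saegusa–Ito oxidation: palladation of the silyl enol ether at C6 and β-hydride elimination from C5 (the only β-hydrogens) should give the C5=C6 enone, with the isolated olefins and the C9/C10 centres untouched.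

**Step 7**
Reactants: 9 ring-B enone
Product: 11 8α-(phenylthiomethyl) ring-B enone, via silyl dienol ether 10 (not isolated)
Conditions: LiN(iPr)2, Me3SiCl, THF, −78 °C; volatiles removed; PhSCH2Cl, ZnBr2 (5 mol%), CH2Cl2, rt
Reagents that add atoms: chloromethyl phenyl sulfide, ClCSc1ccccc1
Why: Kinetic α′-deprotonation (only C8–H is available because C10 is quaternary) and O-silylation give dienol ether 10, whose terminal carbon C8 is alkylated by the thionium ion from PhSCH2Cl/ZnBr2 (Lewis-acid α-alkylation of a silyl enol ether) anti to the C9 side chain, so that the future C17 sits α on a centre that is destroyed later.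

**Step 8**
Reactants: 11 8α-(phenylthiomethyl) ring-B enone
Product: 12 7β-allylic alcohol (C7–OH cis to the C9 side chain, trans to C8–CH2SPh; C5=C6)
Conditions: NaBH4, CeCl3·7H2O, MeOH, −78 °C
Reagents that add atoms: none
Why: Luche 1,2-reduction: hydride should add axially to C7 from the α face (C8 and C9 substituents equatorial), giving the equatorial β alcohol without conjugate reduction or loss of thiophenol.

**Step 9**
Reactants: 12 7β-allylic alcohol, 13 pent-4-enoic acid
Product: 14 7β-pent-4-enoate of 12
Conditions: DCC, DMAP (cat.), CH2Cl2, rt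
Reagents that add atoms: none
Why: Steglich esterification acylates the secondary allylic alcohol with retention at C7 and places C2–C3–C4 and the future carboxyl carbon C19 on the C7 oxygen.

**Step 10**
Reactants: 14 7β-pent-4-enoate
Product: 18 (8βH)-17-(phenylthio)-15-(tert-butyldimethylsilyloxy)-18-norlabda-1,6,13E-trien-19-oic acid (C4 epimers), via silyl ketene acetal 15 (not isolated), via monocyclic silyl ester 16 (not isolated), via bicyclic silyl ester 17 (not isolated)
Conditions: KN(SiMe3)2, Me3SiCl, toluene, −78 → 80 °C; then RuCl2(=CHPh)(PCy3)(H2IMes) (second-generation Grubbs catalyst, 5 mol%), 80 °C; aq. NH4Cl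
Reagents that add atoms: none
Why: KN(SiMe3)2/Me3SiCl converts the ester into silyl ketene acetal 15, which undergoes the Ireland–Claisen [3,3]-sigmatropic rearrangement through a six-membered cyclic transition state in which the C7–O bond breaks as the C4–C5 bond forms, giving silyl ester 16 with the olefin moved to C6=C7. Ring-closing olefin metathesis between the C10 vinyl group and the new allyl group on C4 then forms C1=C2 with loss of ethene and closes ring A as a cyclohexene (closure at the two terminal olefin carbons, not a polar ring closure). Both events are established reaction types: the ester enolate Claisen rearrangement of cyclohex-2-enyl esters and ring-closing metathesis to cyclohexenes flanked by quaternary carbons. C5 is set by the suprafacial course of the shift: C4 arrives on the β face that the C7 oxygen leaves, hence trans to the α vinyl group on C10 and with 5α-H, which is the arrangement that the metathesis turns into the trans ring fusion. C4 is formed as an epimer mixture that is harmless because step 12 passes through the planar enediolate. The step needs enolisation only at the ester α-CH2 (the sole acidic C–H), a single allylic terminus for the shift (C8 is sp3) and metathesis only between the two monosubstituted olefins, which the unreactive cis ring olefin and trisubstituted side-chain olefin should secure.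

**Step 11**
Reactants: 18 bicyclic trienoic acid
Product: 19 (8βH)-17-(phenylthio)-15-(tert-butyldimethylsilyloxy)-18-norlabd-13E-en-19-oic acid (C4 epimers)
Conditions: H2 (3 atm), RhCl(PPh3)3 (10 mol%), benzene–EtOH, rt
Reagents that add atoms: none
Why: Homogeneous hydrogenation with RhCl(PPh3)3 is sensitive to olefin substitution and tolerant of thioethers, so the two cis-disubstituted ring olefins (C1=C2, C6=C7) should be saturated while the trisubstituted C13=C14 olefin is kept; no stereocentre is created.

**Step 12**
Reactants: 19 saturated 18-nor acid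
Product: 20 (8βH)-17-(phenylthio)-15-(tert-butyldimethylsilyloxy)labd-13E-en-19-oic acid (C18 methyl α, C19 acid β)
Conditions: LiN(iPr)2 (2.5 equiv), THF, 0 → 40 °C; MeI, −78 → 0 °C; aq. HCl (pH 3), 0 °C
Reagents that add atoms: iodomethane, CI
Why: α-Alkylation of the carboxylic acid enediolate: iodomethane should attack planar C4 from the α face, away from the axial C20 methyl that is 1,3-diaxial to the β face, which places CH3 equatorial (C18) and CO2H axial (C19) and converts both C4 epimers into one product.

**Step 13**
Reactants: 20 C4-methylated acid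
Product: 22 15-(tert-butyldimethylsilyloxy)labda-8(17),13E-dien-19-oic acid, via sulfoxide 21 (not isolated)
Conditions: NaIO4, MeOH–H2O, 0 °C → rt; then toluene, NaHCO3, 110 °C
Reagents that add atoms: none
Why: Periodate oxidises only the thioether, and thermal syn-elimination of sulfoxide 21 (sulfoxide pyrolysis) can take a β-hydrogen only from C8, so the exocyclic C8=C17 olefin should form regiospecifically while the C8 stereocentre is removed.

**Step 14**
Reactants: 22 silyl ether acid
Product: 23 isocupressic acid
Conditions: HF·pyridine, pyridine, THF, 0 °C → rt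
Reagents that add atoms: none
Why: Fluoride-driven cleavage of the primary silyl ether frees C15–OH under buffered conditions that should leave the exocyclic olefin and the acid untouched.

**Step 15**
Reactants: 23 isocupressic acid
Product: 24 15-acetoxyisocupressic acid
Conditions: Ac2O, pyridine, DMAP (cat.), CH2Cl2, 0 °C → rt; aq. NaHCO3
Reagents that add atoms: acetic anhydride, CC(=O)OC(C)=O
Why: DMAP-catalysed acetylation of the primary allylic alcohol; the hindered tertiary acid gives at most a mixed anhydride that is hydrolysed on bicarbonate work-up.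

**Compound list**

1 | geraniol, (2E)-3,7-dimethylocta-2,6-dien-1-ol | CC(C)=CCC/C(C)=C/CO | starting material
2 | geranyl tert-butyldimethylsilyl ether | CC(C)=CCC/C(C)=C/CO[Si](C)(C)C(C)(C)C | intermediate
3 | (2E,6E)-8-(tert-butyldimethylsilyloxy)-2,6-dimethylocta-2,6-dien-1-ol | OC/C(C)=C/CC/C(C)=C/CO[Si](C)(C)C(C)(C)C | intermediate (not isolated)
4 | (2E,6E)-8-(tert-butyldimethylsilyloxy)-2,6-dimethylocta-2,6-dienal | O=C/C(C)=C/CC/C(C)=C/CO[Si](C)(C)C(C)(C)C | intermediate
5 | but-3-en-2-one (methyl vinyl ketone) | CC(=O)C=C | starting material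
6 | 2-(triisopropylsilyloxy)buta-1,3-diene | C=CC(=C)O[Si](C(C)C)(C(C)C)C(C)C | intermediate
7 | (1S,6S)-6-[(3E)-5-(tert-butyldimethylsilyloxy)-3-methylpent-3-en-1-yl]-1-methyl-4-(triisopropylsilyloxy)cyclohex-3-ene-1-carbaldehyde | C1C(O[Si](C(C)C)(C(C)C)C(C)C)=CC[C@](C)(C=O)[C@H]1CC/C(C)=C/CO[Si](C)(C)C(C)(C)C | intermediate
8 | 10α-vinyl analogue of 7 (C10: CH3 β, CH=CH2 α; C9 side chain β; C7 silyl enol ether) | C1C(O[Si](C(C)C)(C(C)C)C(C)C)=CC[C@](C)(C=C)[C@H]1CC/C(C)=C/CO[Si](C)(C)C(C)(C)C | intermediate
9 | ring-B enone: 5-[(3E)-5-(tert-butyldimethylsilyloxy)-3-methylpent-3-en-1-yl]-4-methyl-4-vinylcyclohex-2-en-1-one, methyl and side chain cis (C7=O, C5=C6) | C1C(=O)C=C[C@](C)(C=C)[C@H]1CC/C(C)=C/CO[Si](C)(C)C(C)(C)C | intermediate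
10 | trimethylsilyl dienol ether of 9 (C7–OSiMe3, C7=C8, C5=C6) | C1=C(O[Si](C)(C)C)C=C[C@](C)(C=C)[C@H]1CC/C(C)=C/CO[Si](C)(C)C(C)(C)C | intermediate (not isolated)
11 | 8α-(phenylthiomethyl) ring-B enone (CH2SPh on C8, trans to the C9 side chain) | c1ccccc1SC[C@@H]1C(=O)C=C[C@](C)(C=C)[C@H]1CC/C(C)=C/CO[Si](C)(C)C(C)(C)C | intermediate
12 | 7β-allylic alcohol (C7–OH β, C8–CH2SPh α, C9 side chain β, C5=C6) | c1ccccc1SC[C@@H]1[C@@H](O)C=C[C@](C)(C=C)[C@H]1CC/C(C)=C/CO[Si](C)(C)C(C)(C)C | intermediate
13 | pent-4-enoic acid | C=CCCC(=O)O | starting material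
14 | 7β-pent-4-enoate of 12 | c1ccccc1SC[C@@H]1[C@@H](OC(=O)CCC=C)C=C[C@](C)(C=C)[C@H]1CC/C(C)=C/CO[Si](C)(C)C(C)(C)C | intermediate
15 | O-trimethylsilyl ketene acetal of 14 (C4=C19, geometry not defined) | c1ccccc1SC[C@@H]1[C@@H](OC(O[Si](C)(C)C)=CCC=C)C=C[C@](C)(C=C)[C@H]1CC/C(C)=C/CO[Si](C)(C)C(C)(C)C | intermediate (not isolated)
16 | trimethylsilyl 2-(ring-B C5β-yl)pent-4-enoate (C4 on the β face of C5, 5α-H, C6=C7, C10 vinyl; C4 epimers) | c1ccccc1SC[C@@H]1C=C[C@@H](C(CC=C)C(=O)O[Si](C)(C)C)[C@](C)(C=C)[C@H]1CC/C(C)=C/CO[Si](C)(C)C(C)(C)C | intermediate (not isolated)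
17 | trimethylsilyl ester of 18 | c1ccccc1SC[C@@H]1C=C[C@@H]2[C@](C)(C=CCC2C(=O)O[Si](C)(C)C)[C@H]1CC/C(C)=C/CO[Si](C)(C)C(C)(C)C | intermediate (not isolated)
18 | (8βH)-17-(phenylthio)-15-(tert-butyldimethylsilyloxy)-18-norlabda-1,6,13E-trien-19-oic acid, trans-fused (5α-H, 10β-CH3), C4 epimers | c1ccccc1SC[C@@H]1C=C[C@@H]2[C@](C)(C=CCC2C(=O)O)[C@H]1CC/C(C)=C/CO[Si](C)(C)C(C)(C)C | intermediate
19 | (8βH)-17-(phenylthio)-15-(tert-butyldimethylsilyloxy)-18-norlabd-13E-en-19-oic acid, C4 epimers | c1ccccc1SC[C@@H]1CC[C@@H]2[C@](C)(CCCC2C(=O)O)[C@H]1CC/C(C)=C/CO[Si](C)(C)C(C)(C)C | intermediate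
20 | (8βH)-17-(phenylthio)-15-(tert-butyldimethylsilyloxy)labd-13E-en-19-oic acid (C18 methyl α, C19 acid β) | c1ccccc1SC[C@@H]1CC[C@@H]2[C@](C)(CCC[C@]2(C)C(=O)O)[C@H]1CC/C(C)=C/CO[Si](C)(C)C(C)(C)C | intermediate
21 | S-oxide of 20 (sulfoxide, epimers at sulfur) | O=S(c1ccccc1)C[C@@H]1CC[C@@H]2[C@](C)(CCC[C@]2(C)C(=O)O)[C@H]1CC/C(C)=C/CO[Si](C)(C)C(C)(C)C | intermediate (not isolated)
22 | 15-(tert-butyldimethylsilyloxy)labda-8(17),13E-dien-19-oic acid | C=C1CC[C@@H]2[C@](C)(CCC[C@]2(C)C(=O)O)[C@H]1CC/C(C)=C/CO[Si](C)(C)C(C)(C)C | intermediate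
23 | isocupressic acid, 15-hydroxylabda-8(17),13E-dien-19-oic acid | C=C1CC[C@@H]2[C@](C)(CCC[C@]2(C)C(=O)O)[C@H]1CC/C(C)=C/CO | intermediate
24 | 15-acetoxyisocupressic acid, (4S,5R,9S,10R)-15-acetoxylabda-8(17),13E-dien-19-oic acid | C=C1CC[C@@H]2[C@](C)(CCC[C@]2(C)C(=O)O)[C@H]1CC/C(C)=C/COC(C)=O | target

**Step count and risks**

Total step count: 15. Longest linear sequence: 14 steps (steps 1, 2 and 4–15 from geraniol; step 3 prepares the diene).

Steps most likely to fail:

1. Step 10 (key step). The sigmatropic shift may be too slow. In the favoured half-chair the C7 ester is equatorial, and reaching the reactive pseudo-axial arrangement costs two 1,3-diaxial contacts, so fragmentation or hydrolysis of the silyl ketene acetal can overtake rearrangement. Silylamine and chloride residues of the first stage may also shorten the life of the ruthenium carbene before the hindered C10 vinyl group has reacted. The fallback sets out from 12 and comes back at 18, forming the two bonds in separate, enolate-free or separately optimised operations. Heating 12 with triethyl orthoacetate and a trace of propionic acid at 140 °C (orthoester Claisen rearrangement) should give the ethyl ester F1, with C4 as a CH2 group on the β face of C5. Deprotonation with LiN(iPr)2 and alkylation with allyl bromide should give the C4-allyl ester F2. Ring-closing metathesis with the same ruthenium catalyst in CH2Cl2 should give the bicyclic ethyl ester F3, and saponification with LiOH in THF–MeOH–H2O returns acid 18.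

2. Step 4. The trisubstituted enal may add too slowly to the simple siloxy diene at the low temperature that face discrimination needs; raising the temperature risks eroded enantioselectivity and acid-induced loss of silyl groups. The fallback sets out from 4 and 6 and comes back at 7, replacing asymmetric catalysis by resolution. Cycloaddition promoted by Me2AlCl in CH2Cl2 should give 7 together with its enantiomer F4 as a racemate. Condensation with (1R,2R)-N,N′-dimethyl-1,2-diphenylethane-1,2-diamine (molecular sieves, Et2O) should give two diastereomeric imidazolidines, F5 from 7 and F6 from the enantiomer, which are separated by chromatography. Brief hydrolysis of F5 with dilute aqueous acid in a two-phase system returns 7.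

3. Step 11. Slow uptake at the two hindered ring olefins, together with partial binding of the thioether to rhodium, may let reduction or migration of the C13=C14 olefin compete. The fallback goes from 18 directly to 19 with diimide (2-nitrobenzenesulfonyl hydrazide, Et3N, CH2Cl2, rt). This is a metal-free, concerted hydrogen transfer that cannot be inhibited by sulfur and cannot migrate double bonds; it is run to partial conversion with recycling if discrimination between the olefins is modest. It makes no new compound (F0).

**Further compounds**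

F1 | step 10 | ethyl 2-(ring-B C5β-yl)acetate from the orthoester Claisen rearrangement (C6=C7, C10 vinyl, C8–CH2SPh α) | c1ccccc1SC[C@@H]1C=C[C@@H](CC(=O)OCC)[C@](C)(C=C)[C@H]1CC/C(C)=C/CO[Si](C)(C)C(C)(C)C
F2 | step 10 | C4-allylated ethyl ester (ethyl 2-(ring-B C5β-yl)pent-4-enoate, C4 epimers) | c1ccccc1SC[C@@H]1C=C[C@@H](C(CC=C)C(=O)OCC)[C@](C)(C=C)[C@H]1CC/C(C)=C/CO[Si](C)(C)C(C)(C)C
F3 | step 10 | ethyl ester of 18 | c1ccccc1SC[C@@H]1C=C[C@@H]2[C@](C)(C=CCC2C(=O)OCC)[C@H]1CC/C(C)=C/CO[Si](C)(C)C(C)(C)C
F4 | step 4 | enantiomer of 7, (1R,6R) | C1C(O[Si](C(C)C)(C(C)C)C(C)C)=CC[C@@](C)(C=O)[C@@H]1CC/C(C)=C/CO[Si](C)(C)C(C)(C)C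
F5 | step 4 | imidazolidine of 7 with (1R,2R)-N,N′-dimethyl-1,2-diphenylethane-1,2-diamine | CN1[C@H](c2ccccc2)[C@H](N(C)C1[C@@]3(C)CC=C(O[Si](C(C)C)(C(C)C)C(C)C)C[C@@H]3CC/C(C)=C/CO[Si](C)(C)C(C)(C)C)c2ccccc2
F6 | step 4 | diastereomeric imidazolidine of F4 with the same diamine | CN1[C@H](c2ccccc2)[C@H](N(C)C1[C@]3(C)CC=C(O[Si](C(C)C)(C(C)C)C(C)C)C[C@H]3CC/C(C)=C/CO[Si](C)(C)C(C)(C)C)c2ccccc2
F0 | step 11 | none | none
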